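The synthesis rests on making ring A by contracting a six-membered ring. Ring A (C14–C18) is a trans-fused cyclopentanone whose C18 lies between the C17 ketone and the ring-fusion carbon C14, which is the 2-oxocyclopentanecarboxylate pattern a Wolff rearrangement leaves behind. Irradiating a 2-diazo-trans-decalin-1,3-dione in methanol (C12 masked as a dioxolane, trans C14–H/C15–CH3 fusion fixed beforehand by hydroboration) forms C14–C18, closes ring A and leaves an ester on C18 that later becomes the isopropyl methine. Ring D arrives as an alkenyllithium that adds to the C12 ketone; ring C is closed by metathesis and finished by hydroxyl-directed epoxidation.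

Key step: step 8

Locants: ring A = C14–C18 (C17 carbonyl, C18 isopropyl); ring B = C1, C2, C12–C15; ring C = C2–C6 and C10–C12; ring D = C6–C10; C19 = the decalindione carbonyl carbon between C14 and C18, which ends as the isopropyl CH; β = the face of the C15 methyl.
Correction: C18 of the ring-contraction product lies between two carbonyl groups and is configurationally labile, so step 8 cannot fix it; 13 is drawn as the epimer expected to dominate (ester α, trans to the C15 methyl) and the centre is erased in step 9.
Remark on C18: in the target the isopropyl group is β (cis to the C15 methyl, pseudo-axial), judged the less stable epimer of an enolisable centre; it is therefore set kinetically (step 11) and C17 is kept as a silyl ether until the last step.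
Precursor design: the trans fusion of 12 is installed by a stereospecific syn hydroboration, not by equilibration, and the C17 carbonyl is released last under base so that the C12 dioxolane survives.
Assumptions: ketone 1 is taken as a catalogue compound (otherwise one methylation from 1,4-dioxaspiro[4.5]decan-8-one); in step 16 the ligand L* = O,O′-(S)-1,1′-binaphthyl-2,2′-diyl N,N-bis[(S)-1-phenylethyl]phosphoramidite is assumed to give 3R and would be exchanged for its mirror image if a model allylation showed the opposite sense.

Step 1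
Reactants: 1 7-methyl-1,4-dioxaspiro[4.5]decan-8-one (racemic); 2 (S)-1-phenylethylamine; 3 but-3-en-2-one
Product: 5 (S)-7-methyl-7-(3-oxobutyl)-1,4-dioxaspiro[4.5]decan-8-one, via imine 4 (not isolated)
Conditions: 2, TsOH (cat.), PhMe, reflux (Dean–Stark); 3, THF, rt; 10% aq. AcOH, rt
Reagents that add atoms: water, O
Why: Imine 4 reacts through its more substituted secondary enamine tautomer in an aza-ene-type asymmetric Michael addition to 3, the enone approaching the face remote from the phenyl group of the auxiliary, which should set the quaternary C15 centre; mild hydrolysis frees the ketone and returns 2.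

Step 2
Reactants: 5 (S)-7-methyl-7-(3-oxobutyl)-1,4-dioxaspiro[4.5]decan-8-one
Product: 6 (S)-6,6-(ethylenedioxy)-4a-methyl-4,4a,5,6,7,8-hexahydronaphthalen-2(3H)-one
Conditions: NaOMe, MeOH, rt → 50 °C
Reagents that add atoms: none
Why: Intramolecular aldol condensation (second stage of a Robinson annulation) closes ring B onto the ring carbonyl and dehydrates to the C12 enone; the dioxolane is inert to methoxide and the quaternary centre cannot epimerise.

Step 3
Reactants: 6 (S)-6,6-(ethylenedioxy)-4a-methyl-4,4a,5,6,7,8-hexahydronaphthalen-2(3H)-one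
Product: 7 (S)-2,2:6,6-bis(ethylenedioxy)-4a-methyl-1,2,3,4,4a,5,6,7-octahydronaphthalene (C12 and C17 dioxolanes, C14=C19 alkene)
Conditions: HOCH2CH2OH, TsOH (cat.), benzene, reflux (Dean–Stark)
Reagents that add atoms: ethylene glycol, OCCO
Why: Acid-catalysed ketalisation of the cyclohexenone passes through the dienol ether and protonation at the α-carbon, so the C12 dioxolane forms with the double bond moved out of conjugation to C14=C19 (deconjugative ketalisation, as with steroidal 4-en-3-ones).

Step 4
Reactants: 7 bis-dioxolane alkene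
Product: 8 (1R,4aS,8aR)-3,3:7,7-bis(ethylenedioxy)-4a-methyldecahydronaphthalen-1-ol (trans-fused; C19–OH α, C14–H α)
Conditions: BH3·THF, THF, 0 °C → rt; NaOH, H2O2
Reagents that add atoms: hydrogen peroxide, OO
Why: Hydroboration–oxidation places boron on the less substituted C19 and adds H and B syn from the α face, the β face at C19 being blocked by the syn-axial C15 methyl and the axial oxygen of the C17 dioxolane, so C14–H should end α (trans ring fusion) and the C19 hydroxyl α.

Step 5
Reactants: 8 trans-fused C19 alcohol
Product: 9 (4aS,8aR)-3,3:7,7-bis(ethylenedioxy)-4a-methyloctahydronaphthalen-1(2H)-one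
Conditions: Dess–Martin periodinane, NaHCO3, CH2Cl2, rt
Reagents that add atoms: none
Why: Dess–Martin oxidation of the secondary alcohol under buffered, non-epimerising conditions gives the C19 ketone; both dioxolanes tolerate the neutral medium.

Step 6
Reactants: 9 bis-dioxolane ketone
Product: 11 (4aS,8aR)-7,7-(ethylenedioxy)-4a-methylhexahydronaphthalene-1,3(2H,4H)-dione, via vinylogous ester 10 (not isolated)
Conditions: KOH, MeOH/H2O, rt → 50 °C; NaH2PO4 (pH 5), 0 °C
Reagents that add atoms: potassium hydroxide, [K+].[OH-]
Why: Only the C17 dioxolane is β to the ketone, so enolisation at C18 and β-elimination (E1cB, retro-oxa-Michael) open it to 10 with relief of the syn-axial C15–CH3/O contact, and hydroxide addition–elimination (saponification of a vinylogous ester) gives the dione enolate while the base-stable C12 dioxolane is kept; buffered acidification avoids ketal loss.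

Step 7
Reactants: 11 trans-decalin-1,3-dione
Product: 12 (4aS,8aR)-2-diazo-7,7-(ethylenedioxy)-4a-methylhexahydronaphthalene-1,3(2H,4H)-dione
Conditions: 4-acetamidobenzenesulfonyl azide, Et3N, MeCN, 0 °C → rt
Reagents that add atoms: 4-acetamidobenzenesulfonyl azide, CC(=O)Nc1ccc(cc1)S(=O)(=O)N=[N+]=[N-]
Why: Regitz diazo transfer to the doubly activated C18 methylene of a cyclic 1,3-dione is standard and runs under amine base that neither enolises C14 nor harms the ketal.

Step 8
Reactants: 12 2-diazo-trans-decalin-1,3-dione
Product: 13 methyl (1S,3aS,7aS)-6,6-(ethylenedioxy)-3a-methyl-2-oxooctahydro-1H-indene-1-carboxylate (C17 ketone, C18 ester, C12 dioxolane)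
Conditions: hν (365 nm), MeOH, rt
Reagents that add atoms: methanol, CO
Why: Excitation of 12 expels N2 and, concertedly or through the singlet acyl carbene, the C14–C19 σ bond shifts from the carbonyl carbon C19 to C18, giving an α-oxo ketene that methanol traps as the β-keto ester (photochemical Wolff rearrangement). The closest known reaction type is the photolytic contraction of cyclic 2-diazo-1,3-diones to 2-oxocyclopentanecarboxylates. Ring A is closed by a 1,2-shift ring contraction (six- to five-membered) and not by a cyclisation, and the C14–C18 bond forms with retention at the migrating C14, so the trans C14–H/C15–CH3 fusion from step 4 is carried over. The new sp3 centre C18 is not controlled by the rearrangement: it should equilibrate through the enol to the α-ester and is erased in step 9. The step needs C14 to migrate in preference to C16; both acyl σ bonds are held antiperiplanar to the departing N2, so the choice rests on the higher migratory aptitude of the more substituted methine C14 over the neopentyl-type methylene C16, and this has to be verified.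

Step 9
Reactants: 13 β-keto ester
Product: 14 MOM enol ether (C17–OCH2OCH3, C17=C18, CO2CH3 on C18; C14–H α, C15–CH3 β, C12 dioxolane)
Conditions: NaH, MOMCl, THF/DMPU, 0 °C
Reagents that add atoms: chloromethyl methyl ether, COCCl
Why: O-Alkylation of the sodium enolate of a cyclic β-keto ester by the hard electrophile MOMCl in a dipolar medium gives the enol ether, which masks C17, flattens the labile C18 centre and leaves the ester as the only carbonyl group.

Step 10
Reactants: 14 MOM enol ether ester
Product: 16 isopropylidene enone (C17 ketone, C18=C19(CH3)2, C12 dioxolane), via tertiary alcohol 15 (not isolated)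
Conditions: MeLi (3 equiv), Et2O, −78 → 0 °C; 10% aq. oxalic acid, THF, 0 °C
Reagents that add atoms: methyllithium, [Li]C
Why: Double 1,2-addition of methyllithium to the ester of the β-alkoxy enoate gives 15, whose acid-induced ionisation, assisted by the enol ether oxygen and followed by loss of the MOM group, transposes it to the α-isopropylidene ketone (addition to a vinylogous ester, then hydrolysis–dehydration); C19 is now the isopropyl carbon and mild oxalic acid spares the dioxolane.

Step 11
Reactants: 16 isopropylidene enone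
Product: 17 isopropyl ketone (C18–iPr β, C18–H α)
Conditions: H2 (1 atm), Pd/C, EtOAc, rt
Reagents that add atoms: none
Why: Heterogeneous hydrogenation of the conjugated tetrasubstituted enone should deliver hydrogen to C18 from the α face, the β face being shielded by the 1,3-related C15 methyl, which places the isopropyl group β under kinetic control; the crude ketone is reduced at once.

Step 12
Reactants: 17 isopropyl ketone
Product: 18 C17 alcohol (C17–OH β, C18–iPr β)
Conditions: LiAlH4, Et2O, −78 → −20 °C
Reagents that add atoms: none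
Why: Low-temperature hydride reduction is fast and non-enolising, so C18 is preserved; hydride should attack C17 from the α face, anti to the β isopropyl and C15 methyl groups, and the C17 configuration is of no consequence because it is re-oxidised in step 31.

Step 13
Reactants: 18 C17 alcohol
Product: 19 C17 tert-butyldimethylsilyl ether
Conditions: TBSOTf, 2,6-lutidine, CH2Cl2, −78 → 0 °C
Reagents that add atoms: tert-butyldimethylsilyl triflate, CC(C)(C)[Si](C)(C)OS(=O)(=O)C(F)(F)F
Why: Silylation of the hindered secondary alcohol with the silyl triflate and a hindered base gives an ether that withstands the acid, base, organolithium and metathesis steps ahead.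

Step 14
Reactants: 19 silyl ether dioxolane
Product: 20 C12 ketone (C17–OTBS, C18–iPr β)
Conditions: PPTS, acetone/H2O, 60 °C
Reagents that add atoms: water, O
Why: Mild aqueous acid hydrolyses the dioxolane (acetal hydrolysis) while the hindered secondary silyl ether survives, and no stereocentre is at risk because C18 is no longer α to a carbonyl group.

Step 15
Reactants: 20 C12 ketone
Product: 21 trimethylsilyl enol ether with C2=C12 double bond
Conditions: LDA, TMSCl, THF, −78 °C
Reagents that add atoms: chlorotrimethylsilane, C[Si](C)(C)Cl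
Why: Kinetic deprotonation with in-situ silylation should give the enol ether towards C2, the direction favoured for ketones of the 5α-3-keto-steroid type, where a C12=C13 double bond would strain the trans ring fusion.

Step 16
Reactants: 21 silyl enol ether; 22 (E)-but-2-enyl methyl carbonate
Product: 23 2α-[(R)-but-3-en-2-yl] ketone (C2–H β, C3 R)
Conditions: [Ir(cod)Cl]2 (2 mol%), L* (4 mol%), CsF, ZnF2 (cat.), DME, 50 °C; DBU, CH2Cl2, rt
Reagents that add atoms: none
Why: Iridium-catalysed allylic alkylation of the fluoride-activated silyl enol ether attacks the substituted terminus of the crotyl unit (branched-selective allylic substitution), the phosphoramidite ligand controlling the new C3 centre, while C2 is alkylated and then equilibrated with DBU to the equatorial 2α epimer.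

Step 17
Reactants: 24 3-(trimethylsilyl)propynal; 25 1-(triphenylphosphoranylidene)propan-2-one
Product: 26 (E)-6-(trimethylsilyl)hex-3-en-5-yn-2-one
Conditions: CH2Cl2, rt
Reagents that add atoms: none
Why: Wittig olefination of the aldehyde with the stabilised acetonyl ylide gives the (E)-enone and leaves the silyl alkyne untouched.

Step 18
Reactants: 26 (E)-enynone
Product: 27 (R,E)-6-(trimethylsilyl)hex-3-en-5-yn-2-ol
Conditions: (S)-2-methyl-CBS-oxazaborolidine (10 mol%), catecholborane, PhMe, −78 °C
Reagents that add atoms: none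
Why: Corey–Bakshi–Shibata reduction with the (S)-oxazaborolidine differentiates the large enynyl and small methyl groups and should give the (R)-allylic alcohol by 1,2-reduction.

Step 19
Reactants: 27 (R)-enynol; 28 allyl bromide
Product: 29 trimethyl[(3E,5R)-5-(prop-2-enyloxy)hex-3-en-1-ynyl]silane
Conditions: NaH, THF, 0 °C → rt
Reagents that add atoms: none
Why: Williamson etherification of the sodium alkoxide gives the bis(allylic) ether without touching the carbinol stereocentre.

Step 20
Reactants: 29 bis(allylic) ether
Product: 31 (2R,3S)-2-methyl-3-[(E)-prop-1-enyl]-5-(trimethylsilyl)pent-4-ynal, via (E)-propenyl ether 30 (not isolated)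
Conditions: [Ir(coe)2Cl]2 (1 mol%), PCy3, NaBPh4, CH2Cl2/acetone, rt; PPh3, ClCH2CH2Cl, 80 °C
Reagents that add atoms: none
Why: The cationic iridium–phosphine catalyst isomerises only the terminal allyl group to the (E)-propenyl ether, and heating triggers a Claisen rearrangement through a chair transition state with the carbinol methyl equatorial, transferring chirality to give the 2,3-syn aldehyde with C7 and C6 set and an (E)-propenyl group on C6.

Step 21
Reactants: 31 aldehyde
Product: 32 [(3S,4S)-4-methyl-3-[(E)-prop-1-enyl]hex-5-en-1-ynyl]trimethylsilane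
Conditions: Ph3PCH3Br, KHMDS, THF, −78 → 0 °C
Reagents that add atoms: methylenetriphenylphosphorane, C=P(c1ccccc1)(c1ccccc1)c1ccccc1
Why: Wittig methylenation with the non-stabilised ylide at low temperature adds C9 without epimerising the α-stereocentre C7.

Step 22
Reactants: 32 terminal alkene
Product: 33 (3S,4R)-3-methyl-4-[(E)-prop-1-enyl]-6-(trimethylsilyl)hex-5-yn-1-ol
Conditions: 9-BBN, THF, 0 °C → rt; aq. H2O2, NaHCO3, 0 °C
Reagents that add atoms: hydrogen peroxide, OO
Why: Hydroboration with the bulky 9-BBN is selective for the terminal alkene over the (E)-disubstituted alkene and the silyl alkyne and places boron on the terminal carbon, and buffered peroxide oxidation keeps the alkynyl C–Si bond.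

Step 23
Reactants: 33 primary alcohol
Product: 34 [(3R,4S)-6-iodo-4-methyl-3-[(E)-prop-1-enyl]hex-1-ynyl]trimethylsilane
Conditions: I2, PPh3, imidazole, CH2Cl2, 0 °C
Reagents that add atoms: iodine, II
Why: Appel-type iodination converts the primary alcohol into the iodide under neutral conditions.

Step 24
Reactants: 34 iodo alkyne
Product: 36 trimethyl[(Z)-1-[(2R,3S)-3-methyl-2-[(E)-prop-1-enyl]cyclopentylidene]ethyl]silane, via vinyllithium 35 (not isolated)
Conditions: t-BuLi (2.2 equiv), pentane/Et2O, −78 → −40 °C; MeI, THF, −78 → 0 °C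
Reagents that add atoms: iodomethane, CI
Why: Iodine–lithium exchange gives a primary alkyllithium that closes ring D by 5-exo-dig syn carbolithiation of the silyl alkyne (the internal propenyl group is not a competent acceptor), so in 35 lithium is cis to C9 and silicon cis to C6, and low-temperature methylation with retention fixes that geometry; the preset C6 and C7 centres end cis on ring D.

Step 25
Reactants: 36 vinylsilane
Product: 37 (2R,3S)-1-[(Z)-1-iodoethylidene]-3-methyl-2-[(E)-prop-1-enyl]cyclopentane
Conditions: N-iodosuccinimide, MeCN, 0 °C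
Reagents that add atoms: N-iodosuccinimide, O=C1CCC(=O)N1I
Why: Ipso-iododesilylation through a β-silyl cation should proceed with retention of alkene geometry, leaving iodine cis to C6, and the electron-rich tetrasubstituted vinylsilane reacts ahead of the propenyl group.

Step 26
Reactants: 37 alkenyl iodide; 23 allylated C12 ketone
Product: 39 tertiary allylic alcohol (C12–OH α axial, C11 β equatorial, C10=C11 with C12 cis to C6), via alkenyllithium 38 (not isolated)
Conditions: 37, t-BuLi (2 equiv), Et2O, −78 °C; 23, LaCl3·2LiCl, THF, −78 → −30 °C; aq. NH4Cl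
Reagents that add atoms: none
Why: Iodine–lithium exchange with retention gives 38, which adds to the C12 ketone (1,2-addition, Lewis acid additive against enolisation) along the equatorial trajectory favoured for a bulky nucleophile, giving the axial α-hydroxyl and the β-equatorial alkenyl group trans to the C2 side chain.

Step 27
Reactants: 39 diene alcohol
Product: 40 tetracyclic diene (ring C closed, (Z)-C4=C5)
Conditions: second-generation Grubbs catalyst (10 mol%), PhMe (2 mM), 80 °C
Reagents that add atoms: none
Why: Ring-closing metathesis between the vinyl group on C3 and the propenyl group on C6 closes the eight-membered ring C as the (Z)-cycloalkene with loss of propene, the (Z)-tetrasubstituted C10=C11 alkene holding both chains on the same side and being inert to the catalyst.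

Step 28
Reactants: 40 tetracyclic diene
Product: 41 tetracyclic allylic alcohol (C4–C5 saturated, C10=C11 retained)
Conditions: H2 (1 atm), Pd/C, EtOAc, rt
Reagents that add atoms: none
Why: Catalytic hydrogenation saturates only the disubstituted C4=C5 alkene, the tetrasubstituted C10=C11 alkene being too hindered to reduce under these conditions, and no stereocentre is formed.

Step 29
Reactants: 41 tertiary allylic alcohol
Product: 42 C10–C11 epoxide (oxygen syn to C12–OH; C17–OTBS)
Conditions: VO(acac)2 (10 mol%), t-BuOOH, CH2Cl2, 0 °C → rt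
Reagents that add atoms: tert-butyl hydroperoxide, CC(C)(C)OO
Why: Vanadium-catalysed epoxidation is directed by the tertiary allylic C12 hydroxyl, so oxygen is delivered to the face of the ring C alkene syn to that hydroxyl (hydroxyl-directed epoxidation), setting C10 and C11, and the ring holds the alkene Z so the epoxide is cis.

Step 30
Reactants: 42 epoxy silyl ether
Product: 43 C17 alcohol
Conditions: TBAF, THF, 50 °C
Reagents that add atoms: none
Why: Fluoride cleaves the silyl ether (desilylation) while the epoxide and tertiary alcohol are stable to TBAF.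

Step 31
Reactants: 43 epoxy diol
Product: 44 CNP0332295.1
Conditions: Dess–Martin periodinane, NaHCO3, CH2Cl2, 0 °C → rt
Reagents that add atoms: none
Why: Dess–Martin oxidation of the only secondary alcohol under buffered, non-basic conditions gives the C17 ketone without epimerising the adjacent C18 centre, and the tertiary alcohol and epoxide are inert.

Compound list
1 | 7-methyl-1,4-dioxaspiro[4.5]decan-8-one (racemic) | CC1CC2(CCC1=O)OCCO2 | starting material
2 | (S)-1-phenylethylamine | C[C@H](N)c1ccccc1 | starting material
3 | but-3-en-2-one | CC(=O)C=C | starting material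
4 | N-[(S)-1-phenylethyl] imine of 1 (methyl epimers, reacts as enamine) | CC1CC2(CCC1=N[C@@H](C)c1ccccc1)OCCO2 | intermediate
5 | (S)-7-methyl-7-(3-oxobutyl)-1,4-dioxaspiro[4.5]decan-8-one | O=C1CCC2(OCCO2)C[C@]1(C)CCC(C)=O | intermediate
6 | (S)-6,6-(ethylenedioxy)-4a-methyl-4,4a,5,6,7,8-hexahydronaphthalen-2(3H)-one | O=C1CC[C@@]2(C)CC3(OCCO3)CCC2=C1 | intermediate
7 | (S)-2,2:6,6-bis(ethylenedioxy)-4a-methyl-1,2,3,4,4a,5,6,7-octahydronaphthalene | C[C@@]12CCC3(OCCO3)CC1=CCC4(OCCO4)C2 | intermediate
8 | (1R,4aS,8aR)-3,3:7,7-bis(ethylenedioxy)-4a-methyldecahydronaphthalen-1-ol | C[C@@]12CCC3(OCCO3)C[C@H]1[C@H](O)CC4(OCCO4)C2 | intermediate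
9 | (4aS,8aR)-3,3:7,7-bis(ethylenedioxy)-4a-methyloctahydronaphthalen-1(2H)-one | C[C@@]12CCC3(OCCO3)C[C@H]1C(=O)CC4(OCCO4)C2 | intermediate
10 | (4aS,8aR)-7,7-(ethylenedioxy)-3-(2-hydroxyethoxy)-4a-methyl-4a,5,6,7,8,8a-hexahydronaphthalen-1(4H)-one | O=C1C=C(OCCO)C[C@]2(C)CCC3(OCCO3)C[C@@H]12 | intermediate
11 | (4aS,8aR)-7,7-(ethylenedioxy)-4a-methylhexahydronaphthalene-1,3(2H,4H)-dione | O=C1CC(=O)C[C@]2(C)CCC3(OCCO3)C[C@@H]12 | intermediate
12 | (4aS,8aR)-2-diazo-7,7-(ethylenedioxy)-4a-methylhexahydronaphthalene-1,3(2H,4H)-dione | O=C1C(=[N+]=[N-])C(=O)C[C@]2(C)CCC3(OCCO3)C[C@@H]12 | intermediate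
13 | methyl (1S,3aS,7aS)-6,6-(ethylenedioxy)-3a-methyl-2-oxooctahydro-1H-indene-1-carboxylate (C18 labile) | COC(=O)[C@@H]1C(=O)C[C@]2(C)CCC3(OCCO3)C[C@@H]12 | intermediate
14 | MOM enol ether of 13 (C17–OCH2OCH3, C17=C18) | COCOC1=C(C(=O)OC)[C@@H]2CC3(OCCO3)CC[C@@]2(C)C1 | intermediate
15 | tertiary alcohol (C18–C(OH)(CH3)2, C17 MOM enol ether) | COCOC1=C(C(C)(C)O)[C@@H]2CC3(OCCO3)CC[C@@]2(C)C1 | intermediate
16 | C18-isopropylidene C17 ketone, C12 dioxolane | CC(C)=C1C(=O)C[C@]2(C)CCC3(OCCO3)C[C@@H]12 | intermediate
17 | 18β-isopropyl C17 ketone, C12 dioxolane | CC(C)[C@H]1C(=O)C[C@]2(C)CCC3(OCCO3)C[C@@H]12 | intermediate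
18 | 17β-alcohol, 18β-isopropyl, C12 dioxolane | CC(C)[C@H]1[C@@H](O)C[C@]2(C)CCC3(OCCO3)C[C@@H]12 | intermediate
19 | 17β-OTBS ether, C12 dioxolane | CC(C)[C@H]1[C@@H](O[Si](C)(C)C(C)(C)C)C[C@]2(C)CCC3(OCCO3)C[C@@H]12 | intermediate
20 | 17β-OTBS trans-hydrindan-C12-one | CC(C)[C@H]1[C@@H](O[Si](C)(C)C(C)(C)C)C[C@]2(C)CCC(=O)C[C@@H]12 | intermediate
21 | C2=C12 trimethylsilyl enol ether of 20 | CC(C)[C@H]1[C@@H](O[Si](C)(C)C(C)(C)C)C[C@]2(C)CC=C(O[Si](C)(C)C)C[C@@H]12 | intermediate
22 | (E)-but-2-enyl methyl carbonate | C/C=C/COC(=O)OC | starting material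
23 | 2α-[(R)-but-3-en-2-yl] C12 ketone | CC(C)[C@H]1[C@@H](O[Si](C)(C)C(C)(C)C)C[C@]2(C)C[C@H]([C@H](C)C=C)C(=O)C[C@@H]12 | intermediate
24 | 3-(trimethylsilyl)propynal | O=CC#C[Si](C)(C)C | starting material
25 | 1-(triphenylphosphoranylidene)propan-2-one | CC(=O)C=P(c1ccccc1)(c1ccccc1)c1ccccc1 | starting material
26 | (E)-6-(trimethylsilyl)hex-3-en-5-yn-2-one | CC(=O)/C=C/C#C[Si](C)(C)C | intermediate
27 | (R,E)-6-(trimethylsilyl)hex-3-en-5-yn-2-ol | C[C@@H](O)/C=C/C#C[Si](C)(C)C | intermediate
28 | allyl bromide | C=CCBr | starting material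
29 | trimethyl[(3E,5R)-5-(prop-2-enyloxy)hex-3-en-1-ynyl]silane | C[C@@H](OCC=C)/C=C/C#C[Si](C)(C)C | intermediate
30 | (E)-propenyl ether of 27 | C[C@@H](O/C=C/C)/C=C/C#C[Si](C)(C)C | intermediate
31 | (2R,3S)-2-methyl-3-[(E)-prop-1-enyl]-5-(trimethylsilyl)pent-4-ynal | O=C[C@H](C)[C@H](/C=C/C)C#C[Si](C)(C)C | intermediate
32 | [(3S,4S)-4-methyl-3-[(E)-prop-1-enyl]hex-5-en-1-ynyl]trimethylsilane | C=C[C@H](C)[C@H](/C=C/C)C#C[Si](C)(C)C | intermediate
33 | (3S,4R)-3-methyl-4-[(E)-prop-1-enyl]-6-(trimethylsilyl)hex-5-yn-1-ol | OCC[C@H](C)[C@H](/C=C/C)C#C[Si](C)(C)C | intermediate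
34 | [(3R,4S)-6-iodo-4-methyl-3-[(E)-prop-1-enyl]hex-1-ynyl]trimethylsilane | ICC[C@H](C)[C@H](/C=C/C)C#C[Si](C)(C)C | intermediate
35 | α-silyl vinyllithium (Li cis to C9) | [Li]/C([Si](C)(C)C)=C1\CC[C@H](C)[C@@H]1/C=C/C | intermediate
36 | trimethyl[(Z)-1-[(2R,3S)-3-methyl-2-[(E)-prop-1-enyl]cyclopentylidene]ethyl]silane | C/C([Si](C)(C)C)=C1\CC[C@H](C)[C@@H]1/C=C/C | intermediate
37 | (2R,3S)-1-[(Z)-1-iodoethylidene]-3-methyl-2-[(E)-prop-1-enyl]cyclopentane | C/C(I)=C1\CC[C@H](C)[C@@H]1/C=C/C | intermediate
38 | alkenyllithium from 37 | C/C([Li])=C1\CC[C@H](C)[C@@H]1/C=C/C | intermediate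
39 | C12 tertiary allylic alcohol (seco ring C; vinyl on C3, propenyl on C6) | CC(C)[C@H]1[C@@H](O[Si](C)(C)C(C)(C)C)C[C@]2(C)C[C@H]([C@H](C)C=C)[C@](O)(C[C@@H]12)/C(C)=C3/CC[C@H](C)[C@@H]3/C=C/C | intermediate
40 | tetracyclic 4(Z),10-diene, C12–OH, C17–OTBS | CC(C)[C@H]1[C@@H](O[Si](C)(C)C(C)(C)C)C[C@]2(C)C[C@@H]3[C@H](C)/C=C\[C@H]4[C@@H](C)CC/C4=C(C)/[C@@]3(O)C[C@@H]12 | intermediate
41 | tetracyclic 10-ene, C12–OH, C17–OTBS | CC(C)[C@H]1[C@@H](O[Si](C)(C)C(C)(C)C)C[C@]2(C)C[C@@H]3[C@H](C)CC[C@H]4[C@@H](C)CC/C4=C(C)/[C@@]3(O)C[C@@H]12 | intermediate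
42 | C10–C11 epoxide, C12–OH, C17–OTBS | CC(C)[C@H]1[C@@H](O[Si](C)(C)C(C)(C)C)C[C@]2(C)C[C@@H]3[C@H](C)CC[C@H]4[C@@H](C)CC[C@]45O[C@]5(C)[C@@]3(O)C[C@@H]12 | intermediate
43 | C10–C11 epoxide, C12–OH, C17–OH | CC(C)[C@H]1[C@@H](O)C[C@]2(C)C[C@@H]3[C@H](C)CC[C@H]4[C@@H](C)CC[C@]45O[C@]5(C)[C@@]3(O)C[C@@H]12 | intermediate
44 | CNP0332295.1 | CC(C)[C@H]1C(=O)C[C@]2(C)C[C@@H]3[C@H](C)CC[C@H]4[C@@H](C)CC[C@]45O[C@]5(C)[C@@]3(O)C[C@@H]12 | target

Total step count: 31 (steps 1–16 for rings A and B, steps 17–25 for the ring D fragment, steps 26–31 after union). Longest linear sequence: 22 steps (steps 1–16 and 26–31).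

Steps most likely to fail

Step 8: the 1,2-shift may lose regiocontrol, the C16 methylene migrating in competition with C14 and giving the transposed keto ester. The fallback sets out from ketone 9, which has a single enolisable methylene (C18). Trifluoroacetylation (LiHMDS, CF3CO2CH2CF3, THF, −78 °C) would give the α-trifluoroacetyl ketone F1. Deacylative diazo transfer (MsN3, Et3N, MeCN) would give the α-diazo ketone F2, in which C14 is the only carbon on the carbonyl that can migrate. Irradiation in MeOH (Wolff contraction of a cyclic α-diazo ketone) would give the ring A ester F3 with C17 still ketalised. NaOMe in MeOH would open the C17 dioxolane by β-elimination to the 2-hydroxyethyl enol ether F4. Excess MeLi would give the tertiary alcohol F5, and aqueous oxalic acid would return the route at enone 16.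

Step 16: the allylation may suffer from attack at the unsubstituted allyl terminus, erosion of enolate regiochemistry or poor facial control at C3. The fallback sets out from ketone 20. Aldol addition of its lithium enolate (LDA, THF, −78 °C) to acetaldehyde would give the β-hydroxy ketone F6, dehydrated (TsOH, benzene, reflux) to the (E)-2-ethylidene ketone F7. Copper-catalysed conjugate addition of vinylmagnesium bromide (CuBr·SMe2, TMSCl, THF, −78 °C) to the less hindered α face of the s-cis enone, then DBU equilibration at C2, would return the route at 23; any C3 epimer would have to be removed.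

Step 26: proton transfer (enolisation of the hindered ketone by the hindered alkenyllithium) may outrun addition. The fallback sets out from 23 and 37 and makes the C11–C12 bond intramolecularly. Cross-metathesis (second-generation Grubbs catalyst, CH2Cl2, 40 °C) would join the C3 vinyl and C6 propenyl groups to give the keto alkenyl iodide F8. Diimide reduction (TsNHNH2, NaOAc, DME/H2O, 85 °C) would saturate C4=C5 to give F9. Nozaki–Hiyama–Kishi cyclisation (CrCl2, NiCl2 cat., DMSO, rt) would close ring C and return the route at 41.

Further compounds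
F1 | step 8 | α-trifluoroacetyl derivative of 9 at C18 | O=C1C(C(=O)C(F)(F)F)C2(OCCO2)C[C@]3(C)CCC4(OCCO4)C[C@@H]13
F2 | step 8 | C18 α-diazo ketone with C12 and C17 dioxolanes | O=C1C(=[N+]=[N-])C2(OCCO2)C[C@]3(C)CCC4(OCCO4)C[C@@H]13
F3 | step 8 | ring A methyl ester on C18 with C12 and C17 dioxolanes (C18 epimers) | COC(=O)C1C2(OCCO2)C[C@]3(C)CCC4(OCCO4)C[C@@H]13
F4 | step 8 | 2-hydroxyethyl enol ether ester (C17–OCH2CH2OH, C17=C18) | COC(=O)C1=C(OCCO)C[C@]2(C)CCC3(OCCO3)C[C@@H]12
F5 | step 8 | tertiary alcohol from F4 (C18–C(OH)(CH3)2) | CC(C)(O)C1=C(OCCO)C[C@]2(C)CCC3(OCCO3)C[C@@H]12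
F6 | step 16 | 2α-(1-hydroxyethyl) C12 ketone (carbinol epimers) | CC(C)[C@H]1[C@@H](O[Si](C)(C)C(C)(C)C)C[C@]2(C)C[C@H](C(C)O)C(=O)C[C@@H]12
F7 | step 16 | (E)-2-ethylidene C12 ketone | CC(C)[C@H]1[C@@H](O[Si](C)(C)C(C)(C)C)C[C@]2(C)C/C(=C\C)C(=O)C[C@@H]12
F8 | step 26 | cross-metathesis product: C12 ketone linked through (E)-C4=C5 to the ring D alkenyl iodide | CC(C)[C@H]1[C@@H](O[Si](C)(C)C(C)(C)C)C[C@]2(C)C[C@H]([C@H](C)/C=C/[C@H]3[C@@H](C)CC/C3=C(\C)I)C(=O)C[C@@H]12
F9 | step 26 | C4–C5 saturated keto alkenyl iodide | CC(C)[C@H]1[C@@H](O[Si](C)(C)C(C)(C)C)C[C@]2(C)C[C@H]([C@H](C)CC[C@H]3[C@@H](C)CC/C3=C(\C)I)C(=O)C[C@@H]12
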